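**Retrosynthetic overview**
1. Target 15 ⇒ cut the aryl–O–CH2 allyl ether bond: phenol 14 plus allylic alcohol 13, joined last by Mitsunobu etherification.
2. Lactone 13 ⇒ (S)-epoxide 6 plus lactic acid-derived dioxolanone 9; a new tandem epoxide opening and acyl transfer closes the lactone C–O bond and sets the tertiary carbinol.
3. Epoxide 6 ⇒ aldehyde 3 by enantioselective α-chlorination, reduction and oxirane closure (C–O bond formed with inversion).
4. Aldehyde 3 ⇒ geranyl acetate 1 by cleavage of the distal alkene; the E alkene is bought in.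
5. Ring order: coumarin bought; temporary oxirane (step 2) and dioxolanone (step 3); the γ-lactone (step 4) is the only ring of the target that is built.

Assumption: 7-hydroxy-8-methoxycoumarin (hydrangetin, 14) is bought as a catalogue compound.

**Route**

Step 1
Reactants: 1 geranyl acetate
Product: 3 [(2E)-3-methyl-6-oxohex-2-en-1-yl] acetate, via 6,7-epoxygeranyl acetate 2 (not isolated)
Conditions: mCPBA (1.05 equiv), NaHCO3, CH2Cl2, 0 °C; then H5IO6, THF–H2O, 0 °C
Reagents that add atoms: mCPBA, O=C(OO)c1cccc(Cl)c1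
Why: Prilezhaev epoxidation is selective for the distal trisubstituted alkene because the 2,3-alkene is deactivated by the allylic acetate, and periodic acid then hydrolyses the oxirane and cleaves the glycol (Malaprade cleavage) to the aldehyde, leaving the E alkene untouched.

Step 2
Reactants: 3 [(2E)-3-methyl-6-oxohex-2-en-1-yl] acetate
Product: 6 (2E)-3-methyl-4-[(2S)-oxiran-2-yl]but-2-en-1-ol, via chloro aldehyde 4 (not isolated), via chlorohydrin 5 (not isolated)
Conditions: NCS (1.1 equiv), (2S,5S)-2,5-diphenylpyrrolidine (10 mol %), CH2Cl2, 0 °C to rt; then NaBH4, MeOH, 0 °C; then KOH, EtOH–H2O, rt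
Reagents that add atoms: none
Why: Enamine-catalysed α-chlorination puts chlorine on the enamine face anti to the flanking phenyl of the catalyst (the (2S,5S) antipode is predicted from this steric model to give the R chloride, and the other antipode is used if the sense is found opposite), NaBH4 reduces the labile aldehyde at once, and hydroxide closes the oxirane by intramolecular Williamson displacement with inversion (R chloride to S epoxide) while saponifying the acetate.

Step 3
Reactants: 7 (S)-lactic acid; 8 pivalaldehyde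
Product: 9 (2S,5S)-2-tert-butyl-5-methyl-1,3-dioxolan-4-one
Conditions: TsOH·H2O (cat.), H2SO4 (cat.), pentane, reflux, Dean–Stark; crystallisation from pentane at −78 °C
Reagents that add atoms: none
Why: Acid-catalysed acetalisation under thermodynamic control favours the cis (2S,5S) dioxolanone, whose acetal carbon stores the lactate chirality for the enolate step (self-regeneration of stereocentres), and low-temperature crystallisation raises the cis:trans ratio to about 96:4.

Step 4
Reactants: 6 (2E)-3-methyl-4-[(2S)-oxiran-2-yl]but-2-en-1-ol; 9 (2S,5S)-2-tert-butyl-5-methyl-1,3-dioxolan-4-one (1.5 equiv)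
Product: 13 (3R,5S)-3-hydroxy-5-[(2E)-4-hydroxy-2-methylbut-2-en-1-yl]-3-methyloxolan-2-one, via silyl ether 10 (not isolated), via lithium enolate 11 (not isolated), via hydroxy dioxolanone 12 (not isolated)
Conditions: 6, (Me3Si)2NH, Me3SiCl (cat.), CH2Cl2, rt, then evaporation; 9, LiN(iPr)2, THF, −78 °C; add 10, then BF3·OEt2 (1.5 equiv), −78 °C; aq. NH4Cl; then TsOH·H2O (cat.), THF–H2O, rt
Reagents that add atoms: none
Why: Proposed new method: a BF3-assisted opening of a terminal epoxide by the lithium enolate of a lactic acid-derived dioxolanone, coupled in the same flask to acyl transfer; the enolate attacks the unsubstituted oxirane carbon from the face anti to the tert-butyl group (this sets C3 of the lactone as R, as in all alkylations of this enolate, while the S oxirane carbon is not touched), and the freed 4-hydroxyl then attacks the activated acetal-ester carbonyl in a 5-exo-trig acyl transfer that closes the lactone C–O bond, expels pivalaldehyde and frees the tertiary hydroxyl cis to the side chain; the closest known reaction types are the alkyl halide alkylation of this enolate (self-regeneration of stereocentres) and BF3-promoted epoxide opening by lithium ester enolates, acetylides and dithianes.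

Step 5
Reactants: 13 (3R,5S)-3-hydroxy-5-[(2E)-4-hydroxy-2-methylbut-2-en-1-yl]-3-methyloxolan-2-one; 14 7-hydroxy-8-methoxy-2H-chromen-2-one
Product: 15 (3R,5S)-3-hydroxy-5-{(2E)-4-[(8-methoxy-2-oxo-2H-chromen-7-yl)oxy]-2-methylbut-2-en-1-yl}-3-methyloxolan-2-one
Conditions: PPh3, DIAD, THF, 0 °C to rt
Reagents that add atoms: none
Why: Mitsunobu etherification: the acidic 7-OH of 14 (pKa about 8) is alkylated by SN2 displacement at the primary allylic oxyphosphonium carbon so the E alkene is kept, while the tertiary alcohol and both lactones are inert and no stereocentre is touched.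

**Compound list**
1 | geranyl acetate, [(2E)-3,7-dimethylocta-2,6-dien-1-yl] acetate | CC(C)=CCC/C(C)=C/COC(C)=O | starting material
2 | [(2E)-5-(3,3-dimethyloxiran-2-yl)-3-methylpent-2-en-1-yl] acetate (6,7-epoxygeranyl acetate, racemic at the oxirane carbon) | CC(=O)OC/C=C(\C)CCC1OC1(C)C | intermediate
3 | [(2E)-3-methyl-6-oxohex-2-en-1-yl] acetate | CC(=O)OC/C=C(\C)CCC=O | intermediate
4 | [(2E,5R)-5-chloro-3-methyl-6-oxohex-2-en-1-yl] acetate | CC(=O)OC/C=C(\C)C[C@@H](Cl)C=O | intermediate
5 | [(2E,5R)-5-chloro-6-hydroxy-3-methylhex-2-en-1-yl] acetate | CC(=O)OC/C=C(\C)C[C@@H](Cl)CO | intermediate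
6 | (2E)-3-methyl-4-[(2S)-oxiran-2-yl]but-2-en-1-ol | OC/C=C(\C)C[C@H]1CO1 | intermediate
7 | (S)-lactic acid | C[C@H](O)C(=O)O | starting material
8 | pivalaldehyde (2,2-dimethylpropanal) | CC(C)(C)C=O | starting material
9 | (2S,5S)-2-tert-butyl-5-methyl-1,3-dioxolan-4-one (cis) | C[C@@H]1O[C@H](C(C)(C)C)OC1=O | intermediate
10 | trimethyl({(2E)-3-methyl-4-[(2S)-oxiran-2-yl]but-2-en-1-yl}oxy)silane | C[Si](C)(C)OC/C=C(\C)C[C@H]1CO1 | intermediate
11 | lithium (2S)-2-tert-butyl-5-methyl-1,3-dioxol-4-olate | CC1=C([O-])O[C@@H](C(C)(C)C)O1.[Li+] | intermediate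
12 | (2S,5R)-2-tert-butyl-5-[(2S,4E)-2-hydroxy-4-methyl-6-(trimethylsilyloxy)hex-4-en-1-yl]-5-methyl-1,3-dioxolan-4-one | C[C@]1(C[C@@H](O)C/C(C)=C/CO[Si](C)(C)C)O[C@H](C(C)(C)C)OC1=O | intermediate
13 | (3R,5S)-3-hydroxy-5-[(2E)-4-hydroxy-2-methylbut-2-en-1-yl]-3-methyloxolan-2-one | OC/C=C(\C)C[C@H]1C[C@@](C)(O)C(=O)O1 | intermediate
14 | 7-hydroxy-8-methoxy-2H-chromen-2-one (hydrangetin) | COc1c(O)ccc2ccc(=O)oc12 | starting material
15 | (3R,5S)-3-hydroxy-5-{(2E)-4-[(8-methoxy-2-oxo-2H-chromen-7-yl)oxy]-2-methylbut-2-en-1-yl}-3-methyloxolan-2-one | COc1c(OC/C=C(\C)C[C@H]2C[C@@](C)(O)C(=O)O2)ccc2ccc(=O)oc12 | target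

**Step count**
Total steps: 5. Longest linear sequence: 4 (steps 1, 2, 4, 5); step 3 is a one-step side branch.

**Three steps most likely to fail**

Step 4 (the proposed new step). The enolate 11 decomposes above about −30 °C, BF3 can divert the epoxide to a rearranged aldehyde, and the acyl transfer may stall at 12. Fallback with known chemistry, setting out from 6 and coming back at 13:
- 6 is silylated (tBuPh2SiCl, imidazole) to the tert-butyldiphenylsilyl ether F1.
- The oxirane is opened at its CH2 terminus by the dilithium dianion of (4-methoxybenzyloxy)acetic acid (2 LiN(iPr)2, THF, 0 °C to rt, Creger-type dianion alkylation) to the hydroxy acid F2.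
- F2 is lactonised (TsOH·H2O cat., toluene) to the 3-alkoxy lactone F3, a mixture of C3 epimers.
- Enolisation (LiN(iPr)2, −78 °C) and MeI put the methyl group trans to the C5 side chain, giving the methylated lactone F4. Here C3 is set by the substrate, not by the lactate auxiliary.
- DDQ removes the 4-methoxybenzyl group to give the hydroxy lactone silyl ether F5, and Bu4NF then gives 13.

Step 2. The enantioselectivity of the chlorination, racemisation of 4 before reduction, and loss of the small polar epoxide 6 on isolation are the risks. Fallback setting out from 3 and coming back at 6, in which the C–O bond is made directly and kept with retention: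
- D-proline-catalysed α-aminoxylation with nitrosobenzene gives the (S)-aminoxy aldehyde F6, reduced in the same flask with NaBH4 to the aminoxy alcohol F7.
- N–O cleavage (Zn, AcOH) gives the (S)-diol F8.
- Selective sulfonylation of the primary hydroxyl (TsCl, Bu2SnO cat., Et3N) gives the monotosylate F9.
- K2CO3 in MeOH closes the oxirane and removes the acetate, giving 6.

Step 5. SN2′ attack, or poor separation of the polar product from the phosphine oxide, may lower the yield. Fallback setting out from 13 and coming back at 15: Appel bromination (CBr4, PPh3, CH2Cl2, 0 °C) gives the allylic bromide F10, which alkylates the phenoxide of 14 (K2CO3, acetone, rt) in a Williamson etherification.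

Further compounds
F1 | step 4 | tert-butyl({(2E)-3-methyl-4-[(2S)-oxiran-2-yl]but-2-en-1-yl}oxy)diphenylsilane | CC(C)(C)[Si](OC/C=C(\C)C[C@H]1CO1)(c1ccccc1)c1ccccc1
F2 | step 4 | (4S,6E)-8-[(tert-butyldiphenylsilyl)oxy]-4-hydroxy-2-[(4-methoxyphenyl)methoxy]-6-methyloct-6-enoic acid (C2 epimers) | COc1ccc(COC(C[C@@H](O)C/C(C)=C/CO[Si](c2ccccc2)(c2ccccc2)C(C)(C)C)C(=O)O)cc1
F3 | step 4 | (5S)-5-{(2E)-4-[(tert-butyldiphenylsilyl)oxy]-2-methylbut-2-en-1-yl}-3-[(4-methoxyphenyl)methoxy]oxolan-2-one (C3 epimers) | COc1ccc(COC2C[C@H](C/C(C)=C/CO[Si](c3ccccc3)(c3ccccc3)C(C)(C)C)OC2=O)cc1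
F4 | step 4 | (3R,5S)-5-{(2E)-4-[(tert-butyldiphenylsilyl)oxy]-2-methylbut-2-en-1-yl}-3-[(4-methoxyphenyl)methoxy]-3-methyloxolan-2-one | COc1ccc(CO[C@]2(C)C[C@H](C/C(C)=C/CO[Si](c3ccccc3)(c3ccccc3)C(C)(C)C)OC2=O)cc1
F5 | step 4 | (3R,5S)-5-{(2E)-4-[(tert-butyldiphenylsilyl)oxy]-2-methylbut-2-en-1-yl}-3-hydroxy-3-methyloxolan-2-one | CC(C)(C)[Si](OC/C=C(\C)C[C@H]1C[C@@](C)(O)C(=O)O1)(c1ccccc1)c1ccccc1
F6 | step 2 | [(2E,5S)-3-methyl-6-oxo-5-(phenylaminooxy)hex-2-en-1-yl] acetate | CC(=O)OC/C=C(\C)C[C@H](ONc1ccccc1)C=O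
F7 | step 2 | [(2E,5S)-6-hydroxy-3-methyl-5-(phenylaminooxy)hex-2-en-1-yl] acetate | CC(=O)OC/C=C(\C)C[C@H](ONc1ccccc1)CO
F8 | step 2 | [(2E,5S)-5,6-dihydroxy-3-methylhex-2-en-1-yl] acetate | CC(=O)OC/C=C(\C)C[C@H](O)CO
F9 | step 2 | [(2E,5S)-5-hydroxy-3-methyl-6-(tosyloxy)hex-2-en-1-yl] acetate | CC(=O)OC/C=C(\C)C[C@H](O)COS(=O)(=O)c1ccc(C)cc1
F10 | step 5 | (3R,5S)-5-[(2E)-4-bromo-2-methylbut-2-en-1-yl]-3-hydroxy-3-methyloxolan-2-one | BrC/C=C(\C)C[C@H]1C[C@@](C)(O)C(=O)O1
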